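## Structural features

The target is a diarylmethane: two benzene rings, each carrying six substituents, joined only through one CH2 carbon. Ring A bears the pentanoyl group at C1, hydroxyls at C2 and C6, a methyl at C3, the only methoxy group at C4 and the bridge at C5; ring B bears the bridge at C1', hydroxyls at C2', C4' and C6', a methyl at C3' and the butanoyl group at C5'. There is no stereocentre, so the whole problem is one of constitution. Each ring is a 1,3,5-trioxygenated benzene with the acyl carbon between two oxygenated carbons, the pattern of a folded tetraketide. The two halves are nearly alike (acyl chains of five and four carbons, one O-methyl among six oxygens), so a union of two preformed phenols pairs partners of almost equal nucleophilicity. The fragile points are the polyphenoxides, which oxidise in air, and the bridge, which is flanked by ortho and para hydroxyls and is cleaved reversibly by acid or base through quinone methides, so that unsymmetrical dimers scramble into symmetrical ones; acid can also close the two ortho hydroxyls across the bridge to a xanthene. The real difficulty is the unsymmetrical union of two fully substituted rings across one carbon without a statistical outcome, together with the placing of six substituents on each ring. The feature that the plan exploits is that C1' of ring B, which holds the bridge, lies between the oxygenated carbons C2' and C6', and that C5', which holds the butanoyl group, lies between C4' and C6': ring B is the Claisen-folded form of a 3,5,7-trioxodecanoate whose C2 carries the bridge, and that C2 is the one nucleophilic carbon (C3) of a 4-hydroxy-2-pyranone.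

## Logic of the disconnections

In one sentence: ring B is closed last, by Claisen condensation of a tetraketide chain set free from 15, a 4-hydroxy-2-pyranone that already carries ring A on the future bridge carbon.

17 to 15 through 16. The C5'–C6' bond of ring B in 17 is cut (retro-Claisen). This opens ring B to the chain 16, in which C6' is the ester carbon C1, C1' is C2 with the bridge, C2' and C4' are the ketone carbons C3 and C5, C3' is the methyl-bearing C4, and C5' is the methylene C6 next to the butanoyl carbonyl C7. 16 has three active C–H sites and is therefore stored as its lactone 15 (C5 enol oxygen closed onto C1). The gain is large: a hexasubstituted benzene becomes a pyranone with three substituents, the position of the butanoyl group is fixed by chain connectivity, and the bridge now ends on a ring that is not yet aromatic. The forward step must open the lactone, prefer Claisen over aldol closure, and leave the bridge intact in base.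

15 to 5 and 13. The bond between the bridge CH2 and C3 of the pyranone ring is cut. C3 is the only nucleophilic carbon of 13 (C5 carries the methyl group), and the ring of 5 is fully substituted, so 5 can act only as an electrophile through 14. The union is therefore a cross-coupling of one electrophile with one mono-nucleophile and cannot give a symmetrical dimer. The forward step must alkylate C3 and not oxygen or the side-chain methylene.

13 to 10 and 11. The bond between the side-chain CH2 and the ketone carbon is cut, which leaves the C6 methyl of 10 as a vinylogous carbanion (12) and 11 as the acyl donor. This brings in the whole butanoyl group in one step. The forward step needs clean formation of a dianion and acylation on carbon.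

10 to 9, and 9 to 6 and 7. The lactone C–O bond is cut, then the C4–C5 bond of 9, which leads to the γ-carbanion of 6 (as 8) and the acetyl donor 7. The future C3' methyl of ring B is present from the start as the terminal methyl of 6. The forward steps need γ-selective acylation and lactonisation.

5 to 4. The bond between C5 of ring A and the aminomethyl carbon is cut (retro-Mannich). 4 has a single free ring position, so no regiochemical question arises.

4 to 3, and 3 to 1 and 2. The O–CH3 bond at C4 is cut, then the bond between ring A and the pentanoyl carbon. 1 is symmetrical, so acylation gives one product; the methylation must single out the hydroxyl para to the acyl group among three.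

## Other disconnections considered

Alternative 1: The cut that comes to mind first is the bridge itself (C1'–CH2 or C5–CH2) with both rings already aromatic: 4 and the ring B ketone A1 are joined by a one-carbon electrophile, or, more selectively, A1 adds to 14 generated from 5. The forward key step is an electrophilic aromatic substitution (Michael addition of the free ring carbon of A1 to a quinone methide). It would be three steps shorter. Its weakness is that the bond is made in the presence of a free, fully activated phloroglucinol ring, and the same quinone methide chemistry can run backwards in the product. Methylene transfer can then lead to the symmetrical dimer A2 and its ring A counterpart, and the two monomers are too alike for reactivity to correct this. In the chosen plan ring B does not exist while the bridge is made, and aromatisation is the last, irreversible event. Alternative 1 is kept as the fallback for step 8.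

Alternative 2: The mirror image of the chosen plan cuts C1–C6 of ring A and makes ring A last from the 4-methoxy-2-pyranone A3, which carries ring B on C3 and a 2-oxohexyl chain on C6. The forward key step is the same methoxide-induced ring opening and Claisen closure; the enol ether masks the central carbonyl of the chain, so the methoxy group would appear at C4, para to the pentanoyl group, by construction. This would solve the O-methyl problem without a selective methylation. It is not chosen for three structural reasons:
- A3 would have to come from the 4-hydroxy compound A4 by methylation of the pyranone hydroxyl in the presence of three free phenols of ring B and an active methylene.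
- An ortho phenoxide of ring B stands five atoms from C4 of the pyranone and can displace the methoxy group through a six-membered transition state, which destroys the very group the plan is meant to secure. In 15 the corresponding oxygen is an oxide and not a leaving group.
- The bridge would again be made with ring B present as a free phloroglucinol.

Protecting ring B would remove these objections but add at least four steps.

Alternative 3: An intermolecular (3+3) construction of ring B cuts C6'–C5' and C2'–C3'. C6'–C1'–C2' would come from the malonate A5 (Michael adduct of 14 with a malonic diester), and C3'–C4'–C5' with the butanoyl group from the 1,3-dianion of octane-3,5-dione A6. The forward key step is a double Claisen condensation. It is rejected on mechanistic grounds. The two outer methylene groups of A6 (C2 and C6) are equally acidic, so the dianion would form on both sides, and the ring isomer A7 (ethyl and propanoyl in place of methyl and butanoyl, same formula) would accompany 17 and be hard to separate. Malonic diesters are also poor acyl donors toward a stabilised enolate, and O-acylation in the second closure would lead to pyranones and not to the benzene ring. The chosen plan assembles the same chain linearly, each carbon with a single role.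

Key step: step 8

Remark: the target has no stereocentre; the enolisable stereocentres of 9 and 16 are drawn without configuration, and poly-β-carbonyl compounds are written as keto or hydroxypyranone tautomers.

## Route

Step 1
Reactants: 1 2-methylbenzene-1,3,5-triol; 2 pentanoyl chloride
Product: 3 1-(2,4,6-trihydroxy-3-methylphenyl)pentan-1-one
Conditions: AlCl3 (3.5 equiv), PhNO2/CH2Cl2, 0 °C to 45 °C; then ice, 1 M HCl
Reagents that add atoms: none
Why: Friedel-Crafts C-acylation of a highly activated arene; the two free ring positions of 1 are equivalent by symmetry, and the aluminium chelate of the first ketone deactivates the ring toward a second acylation.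

Step 2
Reactants: 3 1-(2,4,6-trihydroxy-3-methylphenyl)pentan-1-one
Product: 4 1-(2,6-dihydroxy-4-methoxy-3-methylphenyl)pentan-1-one
Conditions: Me2SO4 (1.0 equiv), K2CO3 (1.0 equiv), acetone, 20 °C to reflux
Reagents that add atoms: dimethyl sulfate, COS(=O)(=O)OC
Why: Williamson O-methylation under acidity control: the hydroxyl para to the acyl group is the most acidic and is ionised first, while the two ortho hydroxyls are tied to the carbonyl by hydrogen bonding and potassium chelation and should react more slowly; one equivalent of reagent limits over-methylation.

Step 3
Reactants: 4 1-(2,6-dihydroxy-4-methoxy-3-methylphenyl)pentan-1-one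
Product: 5 1-{3-[(dimethylamino)methyl]-2,6-dihydroxy-4-methoxy-5-methylphenyl}pentan-1-one
Conditions: Me2N=CH2+ I− (1.2 equiv), MeCN, 0 °C to 20 °C; then aq. NaHCO3
Reagents that add atoms: N,N-dimethylmethylideneammonium iodide (Eschenmoser's salt), C=[N+](C)C.[I-]
Why: Phenolic Mannich reaction with a preformed iminium salt; C5 is the only unsubstituted ring carbon and is ortho and para to hydroxyl groups, so one regioisomer is possible, and the absence of free formaldehyde avoids methylene-bridged self-coupling.

Step 4
Reactants: 6 methyl 3-oxopentanoate; 7 N-methoxy-N-methylacetamide
Product: 9 methyl 4-methyl-3,5-dioxohexanoate, via dilithium dienediolate 8 (not isolated)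
Conditions: LiN(i-Pr)2 (2.2 equiv), THF, 0 °C; then 7, −78 °C to 0 °C; aq. HCl
Reagents that add atoms: none
Why: γ-Acylation of a β-keto ester dianion: the last-formed, least stabilised carbanion at C4 is the more nucleophilic site, and the Weinreb amide gives a chelated tetrahedral adduct that releases the ketone only on work-up, so over-addition and proton transfer from the product are avoided.

Step 5
Reactants: 9 methyl 4-methyl-3,5-dioxohexanoate
Product: 10 4-hydroxy-5,6-dimethyl-2H-pyran-2-one
Conditions: DBU (1.2 equiv), toluene, 80 °C; then 1 M HCl
Reagents that add atoms: none
Why: Base-mediated lactonisation of a 3,5-diketo ester: the C5 enolate oxygen attacks the ester carbonyl (6-exo-trig) and loss of methanol gives the strongly acidic 4-hydroxy-2-pyranone, whose salt formation drives the closure.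

Step 6
Reactants: 10 4-hydroxy-5,6-dimethyl-2H-pyran-2-one; 11 N-methoxy-N-methylbutanamide
Product: 13 4-hydroxy-5-methyl-6-(2-oxopentyl)-2H-pyran-2-one, via dilithium pyranone dianion 12 (not isolated)
Conditions: LiN(i-Pr)2 (2.3 equiv), THF/DMPU, −78 °C to −20 °C; then 11, −78 °C to 0 °C; aq. HCl
Reagents that add atoms: none
Why: Lateral metalation and Claisen-type acylation: after the 4-OH, the C6 methyl is the next acidic site because its carbanion is conjugated through C5=C6 and C3=C4 with the lactone carbonyl, whereas the C5 methyl is cross-conjugated; the carbanion, not the delocalised oxide, should attack the Weinreb amide.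

Step 7
Reactants: 5 1-{3-[(dimethylamino)methyl]-2,6-dihydroxy-4-methoxy-5-methylphenyl}pentan-1-one; 13 4-hydroxy-5-methyl-6-(2-oxopentyl)-2H-pyran-2-one
Product: 15 3-[(2,4-dihydroxy-6-methoxy-5-methyl-3-pentanoylphenyl)methyl]-4-hydroxy-5-methyl-6-(2-oxopentyl)-2H-pyran-2-one, via ortho-quinone methide 14 (not isolated)
Conditions: 13 (1.1 equiv), 1,4-dioxane, 90 °C, argon stream
Reagents that add atoms: none
Why: Thermal loss of dimethylamine from the phenolic Mannich base, assisted by proton transfer from the acidic pyranone, gives 14, and the pyranonate adds through C3 in a Michael addition that restores ring A. 5 can act only as the electrophile (its ring has no free position) and 13 only as the nucleophile (C5 is blocked and the side-chain methylene is far less enolised), so no symmetrical product can form. O-Alkylation is reversible under these conditions and should drain to the C-alkylated product.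

Step 8
Reactants: 15 3-[(2,4-dihydroxy-6-methoxy-5-methyl-3-pentanoylphenyl)methyl]-4-hydroxy-5-methyl-6-(2-oxopentyl)-2H-pyran-2-one
Product: 17 1-{3-[(3-butanoyl-2,4,6-trihydroxy-5-methylphenyl)methyl]-2,6-dihydroxy-4-methoxy-5-methylphenyl}pentan-1-one, via ring-opened triketo ester 16 (not isolated)
Conditions: Mg(OMe)2 (8 equiv), degassed MeOH, reflux, argon; then cold 1 M HCl
Reagents that add atoms: none
Why: Methoxide adds to the lactone carbonyl C2 of the magnesium-chelated pyranonate and the ring opens to the enolate of 16, in which the former lactone carbon is the ester carbon C1; the phenoxide ortho to the bridge can do the same intramolecularly through a six-membered aryl ester, an even better acyl donor that leads to the same chain. The carbanion at C6, activated by the C5 and C7 carbonyls, then attacks C1 in a Claisen (Dieckmann-type) condensation, 6-exo-trig at the ester carbonyl, methoxide leaves, and the resulting cyclohexane-1,3,5-trione tautomerises to aromatic ring B, so that the bond formed is C5'–C6' of the target. The closest known reaction type is the magnesium-methoxide-induced conversion of 6-(2-oxoalkyl)-4-hydroxy-2-pyranones and of 3,5,7-triketo esters into acylphloroglucinols, the laboratory counterpart of the polyketide Claisen cyclisation. The selectivity needed is Claisen over aldol closure: the aldol alternative (C2 onto the C7 ketone) would create a quaternary C2 bearing the arylmethyl group, cannot aromatise and stays reversible, and the C8 methylene is activated by one carbonyl only, whereas the Claisen product is removed irreversibly as its magnesium phenoxide. No stereocentre is formed; the two enolisable stereocentres of 16 (C2 and C4) become sp2 carbons of ring B. The bridge should survive because the ring A phenoxides are ortho to the pentanoyl group and magnesium-chelated, which weakens the push needed to expel the pyranonate, and because ring B, once formed, is fully substituted and held as a chelated phenoxide. Oxygen is excluded because the polyphenoxides are air-sensitive.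

## Compound list

1 | 2-methylbenzene-1,3,5-triol (2,4,6-trihydroxytoluene) | Cc1c(O)cc(O)cc1O | starting material
2 | pentanoyl chloride | CCCCC(Cl)=O | starting material
3 | 1-(2,4,6-trihydroxy-3-methylphenyl)pentan-1-one | CCCCC(=O)c1c(O)cc(O)c(C)c1O | intermediate
4 | 1-(2,6-dihydroxy-4-methoxy-3-methylphenyl)pentan-1-one | CCCCC(=O)c1c(O)cc(OC)c(C)c1O | intermediate
5 | 1-{3-[(dimethylamino)methyl]-2,6-dihydroxy-4-methoxy-5-methylphenyl}pentan-1-one | CCCCC(=O)c1c(O)c(CN(C)C)c(OC)c(C)c1O | intermediate
6 | methyl 3-oxopentanoate | CCC(=O)CC(=O)OC | starting material
7 | N-methoxy-N-methylacetamide | CC(=O)N(C)OC | starting material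
8 | dilithium 1-methoxypenta-1,3-diene-1,3-diolate, the C2,C4-dianion of 6 (not isolated) | [Li+].[Li+].CC=C([O-])C=C([O-])OC | intermediate
9 | methyl 4-methyl-3,5-dioxohexanoate (C4 enolisable, no configuration) | COC(=O)CC(=O)C(C)C(C)=O | intermediate
10 | 4-hydroxy-5,6-dimethyl-2H-pyran-2-one | Cc1oc(=O)cc(O)c1C | intermediate
11 | N-methoxy-N-methylbutanamide | CCCC(=O)N(C)OC | starting material
12 | dilithium dianion of 10, lithium oxide at C4 and lithiomethyl at C6 (not isolated) | [Li+].[Li+].[CH2-]C1=C(C)C([O-])=CC(=O)O1 | intermediate
13 | 4-hydroxy-5-methyl-6-(2-oxopentyl)-2H-pyran-2-one | CCCC(=O)Cc1oc(=O)cc(O)c1C | intermediate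
14 | 3-hydroxy-5-methoxy-4-methyl-6-methylidene-2-pentanoylcyclohexa-2,4-dien-1-one, the ortho-quinone methide from 5 (not isolated) | CCCCC(=O)C1=C(O)C(C)=C(OC)C(=C)C1=O | intermediate
15 | 3-[(2,4-dihydroxy-6-methoxy-5-methyl-3-pentanoylphenyl)methyl]-4-hydroxy-5-methyl-6-(2-oxopentyl)-2H-pyran-2-one | CCCCC(=O)c1c(O)c(C)c(OC)c(Cc2c(O)c(C)c(CC(=O)CCC)oc2=O)c1O | intermediate
16 | methyl 2-[(2,4-dihydroxy-6-methoxy-5-methyl-3-pentanoylphenyl)methyl]-4-methyl-3,5,7-trioxodecanoate, ring-opened form of 15 (C2 and C4 enolisable, no configuration; not isolated) | CCCCC(=O)c1c(O)c(C)c(OC)c(CC(C(=O)OC)C(=O)C(C)C(=O)CC(=O)CCC)c1O | intermediate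
17 | 1-{3-[(3-butanoyl-2,4,6-trihydroxy-5-methylphenyl)methyl]-2,6-dihydroxy-4-methoxy-5-methylphenyl}pentan-1-one | CCCCC(=O)c1c(O)c(C)c(OC)c(Cc2c(O)c(C)c(O)c(C(=O)CCC)c2O)c1O | target

## Step count and risk

Total step count: 8. Longest linear sequence: 5 steps (4, 5, 6, 7, 8; the branch 1, 2, 3, 7, 8 is equally long).

Steps least certain to work:

Step 8 (key step). Two things are most likely to go wrong. The first is base-induced retro-Michael cleavage of the bridge, in which a ring A phenoxide expels the pyranonate and the fragments recombine in other ways. The second is sluggish ring opening of the multiply charged pyranonate, so that oxidation of the phenoxides competes. Fallback: the same ring transformation is applied one step earlier, to 13, which carries no bridge that could be lost; this should give 1-(2,4,6-trihydroxy-3-methylphenyl)butan-1-one F1 (the same compound as A1). F1 then takes up 14, generated thermally from 5 as in step 7, at its single free ring carbon and gives 17 directly under neutral conditions. The fallback sets out from 13 (with 5) and comes back at 17; its price is that the last bond is again made between two aromatic rings.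

Step 7. The likely failures are alkylation of 13 at oxygen or at the side-chain methylene in place of C3, slow loss of the amine, or cyclisation of the adduct to a cyclic ketal between the ortho hydroxyl and the pyranone. Fallback: a reductive alkylation through an aldehyde in place of the quinone methide. 4 is formylated at C5 (Vilsmeier-Haack, POCl3/DMF) to 2,4-dihydroxy-6-methoxy-5-methyl-3-pentanoylbenzaldehyde F2. F2 is condensed with 13 under L-proline catalysis in the presence of a Hantzsch ester, which reduces the Knoevenagel alkylidene as it forms and gives 15. The fallback sets out from 4 and comes back at 15.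

Step 6. The likely failures are incomplete second deprotonation because the monolithium pyranonate is poorly soluble, and proton transfer from the Weinreb amide to the carbanion in place of addition. Fallback: the acidic hydroxyl is masked so that a monoanion suffices. 10 is converted with MOMCl and i-Pr2NEt into 4-(methoxymethoxy)-5,6-dimethyl-2H-pyran-2-one F3. Metalation of F3 at the C6 methyl with LiN(SiMe3)2 under equilibrating conditions and acylation with 11 gives 4-(methoxymethoxy)-5-methyl-6-(2-oxopentyl)-2H-pyran-2-one F4. HCl in MeOH removes the acetal and gives 13. The fallback sets out from 10 and comes back at 13.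

Step 2. The likely failure is methylation at an ortho hydroxyl or double methylation, since the three hydroxyls differ only in acidity and hydrogen bonding. Fallback: selectivity is moved from the methylation to the cleavage. 3 is methylated exhaustively (excess Me2SO4, K2CO3) to 1-(2,4,6-trimethoxy-3-methylphenyl)pentan-1-one F5. BCl3 (CH2Cl2, −20 °C to 20 °C) then cleaves only the two ethers that can chelate boron with the ketone oxygen, those ortho to the carbonyl, and leaves the para methoxy group, giving 4. The fallback sets out from 3 and comes back at 4.

## Further compounds

F1 | step 8 | 1-(2,4,6-trihydroxy-3-methylphenyl)butan-1-one | CCCC(=O)c1c(O)cc(O)c(C)c1O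
F2 | step 7 | 2,4-dihydroxy-6-methoxy-5-methyl-3-pentanoylbenzaldehyde | CCCCC(=O)c1c(O)c(C)c(OC)c(C=O)c1O
F3 | step 6 | 4-(methoxymethoxy)-5,6-dimethyl-2H-pyran-2-one | COCOc1cc(=O)oc(C)c1C
F4 | step 6 | 4-(methoxymethoxy)-5-methyl-6-(2-oxopentyl)-2H-pyran-2-one | CCCC(=O)Cc1oc(=O)cc(OCOC)c1C
F5 | step 2 | 1-(2,4,6-trimethoxy-3-methylphenyl)pentan-1-one | CCCCC(=O)c1c(OC)cc(OC)c(C)c1OC
A1 | alternative 1 | 1-(2,4,6-trihydroxy-3-methylphenyl)butan-1-one | CCCC(=O)c1c(O)cc(O)c(C)c1O
A2 | alternative 1 | 1,1'-[methylenebis(2,4,6-trihydroxy-5-methylbenzene-3,1-diyl)]di(butan-1-one) | CCCC(=O)c1c(O)c(C)c(O)c(Cc2c(O)c(C)c(O)c(C(=O)CCC)c2O)c1O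
A3 | alternative 2 | 3-[(3-butanoyl-2,4,6-trihydroxy-5-methylphenyl)methyl]-4-methoxy-5-methyl-6-(2-oxohexyl)-2H-pyran-2-one | CCCCC(=O)Cc1oc(=O)c(Cc2c(O)c(C)c(O)c(C(=O)CCC)c2O)c(OC)c1C
A4 | alternative 2 | 3-[(3-butanoyl-2,4,6-trihydroxy-5-methylphenyl)methyl]-4-hydroxy-5-methyl-6-(2-oxohexyl)-2H-pyran-2-one | CCCCC(=O)Cc1oc(=O)c(Cc2c(O)c(C)c(O)c(C(=O)CCC)c2O)c(O)c1C
A5 | alternative 3 | dimethyl 2-[(2,4-dihydroxy-6-methoxy-5-methyl-3-pentanoylphenyl)methyl]propanedioate | CCCCC(=O)c1c(O)c(C)c(OC)c(CC(C(=O)OC)C(=O)OC)c1O
A6 | alternative 3 | octane-3,5-dione | CCCC(=O)CC(=O)CC
A7 | alternative 3 | 1-{3-[(3-ethyl-2,4,6-trihydroxy-5-propanoylphenyl)methyl]-2,6-dihydroxy-4-methoxy-5-methylphenyl}pentan-1-one | CCCCC(=O)c1c(O)c(C)c(OC)c(Cc2c(O)c(CC)c(O)c(C(=O)CC)c2O)c1O
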